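(The constants used here belong to no real substance; no experiment stands behind them.)

You charge 0.0250 M of coupling partner against 0.0200 M of substrate in the two hands together, and what you should follow is the amount of partner that reaches substrate.

    coupling partner + left-handed substrate → left-handed product (k1 = 0.824 M⁻¹ s⁻¹, Ea1 = 66.0 kJ mol⁻¹)
    coupling partner + right-handed substrate → right-handed product (k2 = 0.477 M⁻¹ s⁻¹, Ea2 = 55.0 kJ mol⁻¹)
    left-handed substrate + racemization catalyst ⇌ right-handed substrate + racemization catalyst, rate k3*[racemization catalyst]*[left-handed substrate] forward; the back reaction follows from the equilibrium constant (k3 = 523 M⁻¹ s⁻¹, Ea3 = 56.0 kJ mol⁻¹)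
    coupling partner ⇌ dormant form (K4 = 0.46, k4 = 1.25 s⁻¹, Ea4 = 87.0 kJ mol⁻¹, ΔH4 = −33.0 kJ mol⁻¹)
    coupling partner → decomposition product (k5 = 1.85 × 10⁻⁵ s⁻¹, Ea5 = 127 kJ mol⁻¹)
    2 coupling partner → self-condensation product (k6 = 3.22 M⁻¹ s⁻¹, Ea6 = 69.0 kJ mol⁻¹)
    (constants at 90 °C)

| setting | birch | maple | ash |
|---|---|---|---|
| left-handed substrate | 0.010 M | 0.010 M | 0.010 M |
| coupling partner | 2.50 equiv | 2.50 equiv | 2.50 equiv |
| racemization catalyst | 1.6 mol% | 1.6 mol% | 1.6 mol% |
| right-handed substrate | 0.010 M | 0.010 M | 0.010 M |
| time | 4.0 min | 4.0 min | 4.0 min |
| remark | at 120 °C until 2.0 min, from then on at 90 °C |  |  |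
| temperature |  | 120 °C | 90 °C |

- the flask with the highest amount of left-handed product, in percent of the left-handed substrate and right-handed substrate together charged ("all alike" if they lie within 1.5 percentage points) (birch / maple / ash / all alike)
- final left-handed product, as a percentage of the left-handed substrate and right-handed substrate together charged, in birch
- final left-handed product, as a percentage of the left-handed substrate and right-handed substrate together charged, in maple
- final left-handed product, as a percentage of the left-handed substrate and right-handed substrate together charged, in ash

- coupling partner is single-handed; left-handed substrate and right-handed substrate are mirror images of each other, charged as a racemate, each of them at the stated concentration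
- where a step has two of a species, its rate is k times that concentration squared, and two are used at each turn
- all constants are for 90 °C and move with temperature by the activation energies and enthalpies
- the handed part of coupling partner does not stay in what it makes, so the products of the two hands are mirror images too

Here is my own reckoning. Call ka, kb and ks the constants of the left coupling, the right coupling and self-condensation, T the pool of partner (free plus dormant), and f its free share. At 120 °C the constants become ka 4.37 M⁻¹ s⁻¹, kb 1.92 M⁻¹ s⁻¹ and ks 18.4 M⁻¹ s⁻¹, and f is 0.833, against 0.685 at 90 °C. I hold f steady, because at 90 °C the dormant form balances within 0.252 s, shorter than the 6.21 s first half-life of partner by self-condensation. Racemization turns left-handed substrate over at 0.0837 s⁻¹ at 90 °C, faster than coupling at the full charge, 0.0206 s⁻¹, and the same holds at 120 °C. So I take the hands as equal at S each, which gives left-handed product the share s = ka/(ka+kb) of what couples, a selectivity set by the two constants.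

Partner then splits two ways, and the split turns at the crossing pool T× = (ka+kb)S/(2ks f). With S at its charge that is 0.00205 M at 120 °C and 0.00295 M at 90 °C, and the charge stands above both. Above T× more partner goes to itself than to substrate. Below it, partner decays pseudo-first-order on substrate with lifetime τ = 1/(f(ka+kb)S). Integrating from the charge Tc gives T/(T+T×) = [Tc/(Tc+T×)]e^(−t/τ), and the coupled amount C = T× ln[(Tc+T×)/(T+T×)]. For S I take the charge less a quarter of a first-pass C, as my estimate of its mean while coupling goes on.

| | 90 °C | 120 °C |
|---|---|---|
| s | 0.633 | 0.695 |
| mean S | 0.00834 M | 0.00868 M |
| T× | 0.00246 M | 0.00178 M |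
| C at T = nil, share of substrate | 29.7% | 24.1% |
| left-handed product at T = nil | 18.8% | 16.8% |
| τ | 135 s | 22.0 s |

Read s and C together: heat raises the left share but lowers what couples, so the two pull against each other. Now read τ. At 120 °C the switch time holds 5.45 lifetimes, so I reckon that birch keeps 0.0285% of its pool at the cooling, and I give birch and maple the same 16.8%. In ash the 4.0 min holds 1.78 lifetimes, so watch the tail: I reckon the pool at 4.44 × 10⁻⁴ M at that time, and left-handed product at 17.5%. That is 0.70 percentage points above my maple figure, inside the 1.5 points margin.

The forecast put birch at 20.8%, maple at 20.8% and ash at 22%, higher than my figures, and also said all alike, with birch like maple “since almost no partner remains at the switch”.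

The run gives 16.9% in birch, 17.0% in maple and 17.8% in ash: all alike. The neighbour flask is birch with 10.0 equiv of coupling partner, a charge of 0.100 M. Starting again from 0.00205 M, the mean S is 0.00800 M and T× is 0.00164 M, so C is 33.8% and left-handed product 23.5%. Partner rises by a factor 4.00, and the reckoned product by 1.40. That neighbour flask reads 24.0% left-handed product, with 0.0069% of its partner charge left at 4.00 min.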